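Locants and abbreviations used throughout: ring A = benzo ring of the benzodioxane (C4a, C5–C8, C8a); ring B = dioxane ring (O1, C2, C3, O4, C4a, C8a); ring C = the aryl group on C3. In open-chain intermediates the carbons that become C2 and C3 keep these locants. ArC = 3-methoxy-4,5-bis(methoxymethoxy)phenyl; ArAO = 2-bromo-6-methoxy-4-[(1E)-3-[methoxy(methyl)amino]-3-oxoprop-1-en-1-yl]phenoxy; MOM = methoxymethyl; Tr = triphenylmethyl.

## Analysis of the target

Compound 15 is a 1,4-benzodioxane neolignan made of two C6C3 units. Ring A carries OMe at C8 and an (E)-propenal at C6 and is fused to ring B; C2 bears CH2OH and C3 bears ring C, a 3,4-dihydroxy-5-methoxyphenyl group. The only stereocentres are the adjacent C2 and C3, both R, which places CH2OH and ring C trans on ring B. The two ring oxygens are not equivalent: O1, next to C8–OMe and para to C6, holds C2, while O4 holds the benzylic C3, so the two oxygens of a ring-A catechol must be told apart. Sensitive groups are the enal (hydride, nucleophiles, hydrogenation), the free catechol of ring C (oxidation, base) and the C3–O4 bond, a p-hydroxybenzyl aryl ether that can ionise toward a quinone methide under forcing acid or base. The difficulty is absolute control: the radical assembly of ring B offers no handle for a chiral reagent, and C2 and C3 are contiguous carbinol-ether centres with no neighbouring stereocentre to relay from. The feature used here is that C2 is flanked by O1, by C3 and by its exocyclic carbon: with C3 as a ketone and the exocyclic carbon as an ester, H–C2 becomes a doubly activated, freely epimerising methine, so one enantioselective reduction at C3 can fix C2 and C3 together. A second feature is that O4–C4a is an aryl–oxygen bond, which can be made on an aryl bromide without breaking any bond at C2 or C3.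

## Retrosynthetic reasoning

Target 15 is first traced to its protected form 14. Only protecting-group C–O bonds are cut: two MOM acetals on ring C and a trityl ether on the C2 hydroxymethyl. All three are acid-labile, so one final operation releases the catechol and the primary alcohol.

The enal of 14 is traced to the N-methoxy-N-methyl amide 12. An aldehyde on ring A could not survive the hydride steps that set the stereocentres, whereas this amide carries the complete three-carbon chain at the correct oxidation level and gives the enal in one reduction through chelate 13.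

Ring B of 12 is opened at O4–C4a, the aryl–oxygen bond, and not at C3–O4 as is usual for this class. The precursor 11 is then an open-chain bromo alcohol in which bromine marks the place of O4. The forward reaction, a palladium-catalysed etherification, forms the bond on the arene and leaves C2 and C3 as they are. The regiochemistry of the two ring oxygens is therefore decided by the substitution pattern of 5-bromovanillin (3) and not by a selectivity.

Compound 11 is traced through diol 10 to hydroxy ester 9 by functional-group changes only. The primary alcohol must be masked because it, too, could close a six-membered ring onto the bromide. The ester is needed one step earlier to make C2 acidic.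

Hydroxy ester 9 is traced to the racemic keto ester 8 by removing the hydride at C3. This is the key disconnection: 8 has no fixed stereocentre, and the forward reduction has to turn both enantiomers of 8 into one syn-configured product. The syn relationship is what a stereoretentive ring closure needs for the trans ring.

Keto ester 8 is cut at C2–C3. It comes from aldol adduct 7, and 7 from the ester 5 and the aldehyde 2 by an aldol addition whose stereochemical outcome is irrelevant. This cut divides the skeleton into two halves of similar size, each derived from a vanillin-type aldehyde.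

Ester 5 is traced through aldehyde 4 to 5-bromovanillin (3) by a Wittig olefination and an O-alkylation with a haloacetate. Aldehyde 2 is the bis-MOM ether of 5-hydroxyvanillin (1).

## Alternatives that were turned down

Alternative 1: The textbook route cuts both alkyl C–O bonds of ring B (C2–O1 and C3–O4) and takes the stereocentres from a Sharpless asymmetric dihydroxylation. Dihydroxylation of the ring-C (E)-cinnamate ester with K2OsO2(OH)4/(DHQ)2PHAL/K3Fe(CN)6 would give the syn-diol A1. Two invertive etherifications would follow: a Mitsunobu reaction at C2 with a monoprotected ring-A catechol, then closure at C3. It was turned down for three reasons. A syn-diol needs inversion at both carbons to reach the trans ring, and neither inversion is clean: the activated C2–OH next to the free C3–OH tends to close to the glycidic ester, and C3 on the electron-rich ring C ionises instead of reacting by SN2. The phenol partner is a 2,6-disubstituted, differentially protected catechol, which costs extra protecting-group steps. The sequence is no shorter than the chosen one and uses two stoichiometric redox condensations.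

Alternative 2: The biomimetic route cuts ring B into two phenylpropanoids. Oxidation of 5-hydroxyconiferaldehyde A2 and the monolignol A3 with Ag2CO3 would couple O1 to C2 by radical combination, and the resulting quinone methide would be trapped by the second phenol at C3 to give the trans-benzodioxane A4. This is the shortest route and the regiochemistry would follow the natural pattern. It was turned down because the C2–O1 bond forms between two free, achiral radicals, so A4 can only be racemic. A single enantiomer would need a resolution that discards half of the most advanced material. In addition, A3 homo-couples and A2 is over-oxidised to its o-quinone in competition with the cross-coupling.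

Alternative 3: A hydrogenative route cuts the C2–H and C3–H bonds. A ring-A catechol and an α-halo-β-keto ester would be annulated to the 1,4-benzodioxine A5, and asymmetric hydrogenation of the C2=C3 bond would follow. It was turned down for four reasons. The alkene is tetrasubstituted and doubly oxygenated, a class for which enantioselective hydrogenation is much less secure than for 2-monosubstituted benzodioxines. Syn addition of H2 gives the cis ring, so C2 would have to be epimerised through the ester enolate, which can expel the O4 phenoxide and so racemise C3. Hydrogen would also saturate the side-chain alkene, so the propenal would have to be built afterwards. The annulation itself needs regiocontrol on an unsymmetrical catechol.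

Key step: step 6

Remark: 1 and 3 are taken as commercial. The sense of induction in step 6 is assigned by analogy with aryl ketone reductions by the same catalyst; the enantiomeric catalyst would be used if the sense proved opposite.

## Route

Step 1
Reactants: 1 3,4-dihydroxy-5-methoxybenzaldehyde (5-hydroxyvanillin)
Product: 2 3-methoxy-4,5-bis(methoxymethoxy)benzaldehyde
Conditions: MOMCl, i-Pr2NEt, CH2Cl2, 0 °C to rt
Reagents that add atoms: chloromethyl methyl ether, COCCl
Why: Double O-alkylation of the catechol (Williamson-type acetal formation); the MOM ethers are stable to enolates, hydride and palladium/base and are removed by acid at the end.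

Step 2
Reactants: 3 3-bromo-4-hydroxy-5-methoxybenzaldehyde (5-bromovanillin)
Product: 4 ethyl 2-(2-bromo-4-formyl-6-methoxyphenoxy)acetate
Conditions: BrCH2CO2Et, K2CO3, DMF, rt
Reagents that add atoms: ethyl bromoacetate, CCOC(=O)CBr
Why: Williamson ether synthesis; the phenoxide, although flanked by Br and OMe, should react readily with the unhindered activated primary bromide, which fixes O1 on the future C2 while bromine marks the site of O4.

Step 3
Reactants: 4 ethyl 2-(2-bromo-4-formyl-6-methoxyphenoxy)acetate
Product: 5 ethyl 2-(ArAO)acetate, the (E)-N-methoxy-N-methyl cinnamamide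
Conditions: Ph3P=CHC(O)N(OMe)Me, toluene, 80 °C
Reagents that add atoms: N-methoxy-N-methyl-2-(triphenylphosphoranylidene)acetamide, CON(C)C(=O)C=P(c1ccccc1)(c1ccccc1)c1ccccc1
Why: Wittig olefination with an amide-stabilised ylide, which should give the E-alkene; the Weinreb amide carries the side chain at the aldehyde oxidation level in a form inert to ester enolates, transfer hydrogenation and NaBH4.

Step 4
Reactants: 5 ethyl 2-(ArAO)acetate; 2 3-methoxy-4,5-bis(methoxymethoxy)benzaldehyde
Product: 7 ethyl 2-(ArAO)-3-hydroxy-3-ArC-propanoate (racemic syn/anti mixture), via lithium ester enolate 6 (not isolated)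
Conditions: LiN(SiMe3)2, THF, −78 °C; then 2, −78 °C; AcOH quench
Reagents that add atoms: none
Why: Aldol addition of a lithium ester enolate to a non-enolisable aldehyde forms the C2–C3 bond; the amide base deprotonates only the aryloxy-activated CH2, and the configuration of 7 does not matter because step 5 removes C3 and step 6 resets both centres.

Step 5
Reactants: 7 ethyl 2-(ArAO)-3-hydroxy-3-ArC-propanoate
Product: 8 ethyl 2-(ArAO)-3-oxo-3-ArC-propanoate (racemic)
Conditions: Dess–Martin periodinane, CH2Cl2, 0 °C to rt
Reagents that add atoms: none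
Why: Dess–Martin oxidation of the benzylic secondary alcohol under near-neutral conditions that spare the MOM acetals and the enamide; the product is the β-keto ester in which H–C2 is doubly activated.

Step 6
Reactants: 8 ethyl 2-(ArAO)-3-oxo-3-ArC-propanoate (racemic)
Product: 9 ethyl (2S,3R)-2-(ArAO)-3-hydroxy-3-ArC-propanoate
Conditions: RuCl[(S,S)-TsDPEN](p-cymene) (2 mol %), HCO2H/Et3N (5:2), CH2Cl2, 35 °C
Reagents that add atoms: none
Why: Noyori–Ikariya asymmetric transfer hydrogenation under dynamic kinetic resolution, the known reaction of α-alkoxy β-keto esters of aryl ketones. H–C2 of 8 lies between the ketone, the ester and the aryloxy oxygen, so the amine/formic acid medium interconverts the two enantiomers through the enol much faster than either is reduced. The divalent ruthenium hydride, regenerated from formic acid with loss of CO2, passes hydride and proton to the C=O in an outer-sphere six-membered transition state; no ring is closed in this step. C3 is controlled by the catalyst: the (S,S)-diamine complex places the ketone aryl group under the η6-arene (CH/π contact), the same sense that gives (S)-1-phenylethanol, which reads 3R here because C2 outranks the aryl group. C2 is controlled by matching: only the 2S enantiomer of 8 fits this transition state without a clash of its ester and aryloxy groups with the sulfonamide, which leads to the 2,3-syn product as established for α-alkoxy analogues. The step also needs chemoselectivity over the enamide C=C, the aryl bromide and the MOM acetals; the ruthenium hydride reduces only polar C=O bonds and the buffered medium is too weakly acidic to cleave the acetals. Product 9 is no longer acidic at C2, so both centres are fixed once formed.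

Step 7
Reactants: 9 ethyl (2S,3R)-2-(ArAO)-3-hydroxy-3-ArC-propanoate
Product: 10 (2E)-3-[3-bromo-4-{[(1R,2R)-1,3-dihydroxy-1-ArC-propan-2-yl]oxy}-5-methoxyphenyl]-N-methoxy-N-methylprop-2-enamide
Conditions: NaBH4, THF/H2O (3:1), 0 °C to rt
Reagents that add atoms: none
Why: Borohydride reduction of an ester activated by its α-aryloxy and β-hydroxy groups; the conjugated Weinreb amide should not be reduced by NaBH4, and C2 and C3 are untouched (the C2 descriptor changes only through the priority rules).

Step 8
Reactants: 10 the (1R,2R)-diol
Product: 11 (2E)-3-[3-bromo-4-{[(1R,2R)-1-hydroxy-1-ArC-3-(trityloxy)propan-2-yl]oxy}-5-methoxyphenyl]-N-methoxy-N-methylprop-2-enamide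
Conditions: TrCl, Et3N, DMAP (cat.), CH2Cl2, rt
Reagents that add atoms: trityl chloride, ClC(c1ccccc1)(c1ccccc1)c1ccccc1
Why: Tritylation, selective for the primary alcohol on steric grounds; it blocks the hydroxyl that would otherwise close a competing six-membered ring in step 9, and a trityl ether cannot migrate to the neighbouring alkoxide as a silyl ether could.

Step 9
Reactants: 11 the (1R,2R)-bromo alcohol trityl ether
Product: 12 (2E)-3-[(2R,3R)-8-methoxy-3-ArC-2-(trityloxymethyl)-2,3-dihydro-1,4-benzodioxin-6-yl]-N-methoxy-N-methylprop-2-enamide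
Conditions: Pd(OAc)2 (5 mol %), 2-(di-tert-butylphosphino)-1,1'-binaphthyl (6 mol %), Cs2CO3, toluene, 80 °C
Reagents that add atoms: none
Why: Intramolecular Buchwald–Hartwig C–O coupling: zerovalent palladium inserts into the C4a–Br bond, the C3 alkoxide binds, and reductive elimination closes ring B; the C3–O bond is never broken, so the syn open chain gives the trans (2R,3R) ring with retention, and the bulky electron-rich phosphine favours reductive elimination over β-hydride elimination.

Step 10
Reactants: 12 the Weinreb amide of the protected benzodioxane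
Product: 14 (2E)-3-[(2R,3R)-8-methoxy-3-ArC-2-(trityloxymethyl)-2,3-dihydro-1,4-benzodioxin-6-yl]prop-2-enal, via aluminium hemiaminal 13 (not isolated)
Conditions: i-Bu2AlH, THF, −78 °C; then aq. KNaC4H4O6 (potassium sodium tartrate)
Reagents that add atoms: none
Why: Weinreb amide reduction; the N,O-chelated aluminium hemiaminal 13 persists at −78 °C and releases the aldehyde only on work-up, so over-reduction to the allylic alcohol is avoided and the E-alkene is retained.

Step 11
Reactants: 14 the protected enal
Product: 15 (2E)-3-[(2R,3R)-3-(3,4-dihydroxy-5-methoxyphenyl)-2-(hydroxymethyl)-8-methoxy-2,3-dihydro-1,4-benzodioxin-6-yl]prop-2-enal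
Conditions: 3 M aq. HCl/THF (1:4), 40 °C
Reagents that add atoms: none
Why: Acid hydrolysis of the two MOM acetals and the trityl ether in one operation; the enal, the methyl ethers and ring B should tolerate dilute aqueous acid, and any reversible ionisation at C3 can only return to the favoured trans isomer because C2 is not affected.

## Compound list

1 | 3,4-dihydroxy-5-methoxybenzaldehyde (5-hydroxyvanillin) | COc1cc(C=O)cc(O)c1O | starting material
2 | 3-methoxy-4,5-bis(methoxymethoxy)benzaldehyde | COCOc1cc(C=O)cc(OC)c1OCOC | intermediate
3 | 3-bromo-4-hydroxy-5-methoxybenzaldehyde (5-bromovanillin) | COc1cc(C=O)cc(Br)c1O | starting material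
4 | ethyl 2-(2-bromo-4-formyl-6-methoxyphenoxy)acetate | CCOC(=O)COc1c(Br)cc(C=O)cc1OC | intermediate
5 | ethyl 2-{2-bromo-6-methoxy-4-[(1E)-3-[methoxy(methyl)amino]-3-oxoprop-1-en-1-yl]phenoxy}acetate | CCOC(=O)COc1c(Br)cc(/C=C/C(=O)N(C)OC)cc1OC | intermediate
6 | lithium enolate of 5 | [Li+].CCOC([O-])=COc1c(Br)cc(/C=C/C(=O)N(C)OC)cc1OC | intermediate (not isolated)
7 | ethyl 2-{2-bromo-6-methoxy-4-[(1E)-3-[methoxy(methyl)amino]-3-oxoprop-1-en-1-yl]phenoxy}-3-hydroxy-3-[3-methoxy-4,5-bis(methoxymethoxy)phenyl]propanoate (racemic, syn/anti mixture) | CCOC(=O)C(Oc1c(Br)cc(/C=C/C(=O)N(C)OC)cc1OC)C(O)c1cc(OC)c(OCOC)c(OCOC)c1 | intermediate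
8 | ethyl 2-{2-bromo-6-methoxy-4-[(1E)-3-[methoxy(methyl)amino]-3-oxoprop-1-en-1-yl]phenoxy}-3-[3-methoxy-4,5-bis(methoxymethoxy)phenyl]-3-oxopropanoate (racemic) | CCOC(=O)C(Oc1c(Br)cc(/C=C/C(=O)N(C)OC)cc1OC)C(=O)c1cc(OC)c(OCOC)c(OCOC)c1 | intermediate
9 | ethyl (2S,3R)-2-{2-bromo-6-methoxy-4-[(1E)-3-[methoxy(methyl)amino]-3-oxoprop-1-en-1-yl]phenoxy}-3-hydroxy-3-[3-methoxy-4,5-bis(methoxymethoxy)phenyl]propanoate | CCOC(=O)[C@@H](Oc1c(Br)cc(/C=C/C(=O)N(C)OC)cc1OC)[C@H](O)c1cc(OC)c(OCOC)c(OCOC)c1 | intermediate
10 | (2E)-3-[3-bromo-4-{[(1R,2R)-1,3-dihydroxy-1-[3-methoxy-4,5-bis(methoxymethoxy)phenyl]propan-2-yl]oxy}-5-methoxyphenyl]-N-methoxy-N-methylprop-2-enamide | OC[C@@H](Oc1c(Br)cc(/C=C/C(=O)N(C)OC)cc1OC)[C@H](O)c1cc(OC)c(OCOC)c(OCOC)c1 | intermediate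
11 | (2E)-3-[3-bromo-4-{[(1R,2R)-1-hydroxy-1-[3-methoxy-4,5-bis(methoxymethoxy)phenyl]-3-(triphenylmethoxy)propan-2-yl]oxy}-5-methoxyphenyl]-N-methoxy-N-methylprop-2-enamide | c1ccccc1C(c1ccccc1)(c1ccccc1)OC[C@@H](Oc1c(Br)cc(/C=C/C(=O)N(C)OC)cc1OC)[C@H](O)c1cc(OC)c(OCOC)c(OCOC)c1 | intermediate
12 | (2E)-N-methoxy-3-[(2R,3R)-8-methoxy-3-[3-methoxy-4,5-bis(methoxymethoxy)phenyl]-2-[(triphenylmethoxy)methyl]-2,3-dihydro-1,4-benzodioxin-6-yl]-N-methylprop-2-enamide | c1ccccc1C(c1ccccc1)(c1ccccc1)OC[C@H]1Oc2c(OC)cc(/C=C/C(=O)N(C)OC)cc2O[C@@H]1c1cc(OC)c(OCOC)c(OCOC)c1 | intermediate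
13 | diisobutylaluminium hemiaminal of 12 (O-aluminated tetrahedral adduct at the amide carbon, that carbon unassigned) | c1ccccc1C(c1ccccc1)(c1ccccc1)OC[C@H]1Oc2c(OC)cc(/C=C/C(O[Al](CC(C)C)CC(C)C)N(C)OC)cc2O[C@@H]1c1cc(OC)c(OCOC)c(OCOC)c1 | intermediate (not isolated)
14 | (2E)-3-[(2R,3R)-8-methoxy-3-[3-methoxy-4,5-bis(methoxymethoxy)phenyl]-2-[(triphenylmethoxy)methyl]-2,3-dihydro-1,4-benzodioxin-6-yl]prop-2-enal | c1ccccc1C(c1ccccc1)(c1ccccc1)OC[C@H]1Oc2c(OC)cc(/C=C/C=O)cc2O[C@@H]1c1cc(OC)c(OCOC)c(OCOC)c1 | intermediate
15 | (2E)-3-[(2R,3R)-3-(3,4-dihydroxy-5-methoxyphenyl)-2-(hydroxymethyl)-8-methoxy-2,3-dihydro-1,4-benzodioxin-6-yl]prop-2-enal | OC[C@H]1Oc2c(OC)cc(/C=C/C=O)cc2O[C@@H]1c1cc(OC)c(O)c(O)c1 | target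

## Step count and least certain steps

Total: 11 steps. Longest linear sequence: 10 steps (3 to 15, steps 2–11); step 1 prepares the second fragment.

Step 6 (key step). The catalyst may discriminate poorly between the two enantiomers of 8, because the 2,6-disubstituted aryloxy group is larger than the alkoxy groups for which syn selectivity is established. Hydride transfer to the electron-rich ketone may also be slow. The fallback sets out from 5 and returns at 10; it gives up the dynamic resolution for an auxiliary-controlled C2–C3 bond formation. Ester 5 is saponified selectively (LiOH, THF/H2O) to the aryloxyacetic acid F1. Its pivaloyl mixed anhydride acylates lithiated (4S)-4-benzyl-1,3-oxazolidin-2-one to give the N-acyl oxazolidinone F2. An Evans syn-aldol reaction (Bu2BOTf, i-Pr2NEt, CH2Cl2, −78 °C, then 2) should give the syn-aldol adduct F3 with the same (2S,3R) configuration as 9. Reductive removal of the auxiliary with NaBH4 in THF/H2O then gives diol 10.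

Step 9. β-Hydride elimination from the palladium alkoxide at the benzylic C3–H may compete, giving ketone formation and loss of bromine, and reductive elimination at the electron-rich ring may be slow. The fallback sets out from 10 and returns at 12; it turns the bromide into the missing phenol and closes ring B at C3 instead. Miyaura borylation of 10 (Pd(dppf)Cl2, B2pin2, KOAc, dioxane, 90 °C) gives the aryl boronate F4. Oxidation with NaBO3·4H2O in THF/H2O gives the phenol F5. Catalytic camphorsulfonic acid in CH2Cl2 ionises the electron-rich benzylic alcohol, and the neighbouring phenol traps the cation to give the hydroxymethyl benzodioxane F6. This closure is reversible and should settle on the trans isomer, with C2 from step 6 unchanged. Tritylation as in step 8 gives 12.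

Step 11. The acid may drive side processes on the unmasked catechol ring: capture of released formaldehyde or of the trityl cation, and ionisation at C3 with partial loss of the trans configuration while the enal is present. The fallback sets out from 12 and returns at 15; it reverses the order of deprotection and reduction. Amide 12 is deprotected with HCl in MeOH, where no aldehyde is present and formaldehyde is trapped by the solvent, to give the free catechol amide F7. Excess i-Bu2AlH in THF at −78 °C then reduces the Weinreb amide of F7, through the same chelate type as 13, to 15.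

Step 4. Enolate 6 may add in conjugate fashion to the enamide of a second molecule or self-condense before it meets the aldehyde. The fallback sets out from 3 and 2 and returns at 8; it joins the halves by O-alkylation instead of C–C bond formation. Wittig olefination of 3 with the ylide of step 3 gives the bromophenol amide F8. A Roskamp reaction of 2 (ethyl diazoacetate, SnCl2, CH2Cl2) gives the β-keto ester F9, and N-chlorosuccinimide gives the α-chloro-β-keto ester F10. Alkylation of F8 with F10 (K2CO3, acetone) forms the C2–O1 bond and gives 8 directly.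

## Further compounds

F1 | step 6 | 2-{2-bromo-6-methoxy-4-[(1E)-3-[methoxy(methyl)amino]-3-oxoprop-1-en-1-yl]phenoxy}acetic acid | OC(=O)COc1c(Br)cc(/C=C/C(=O)N(C)OC)cc1OC
F2 | step 6 | (4S)-4-benzyl-3-(2-{2-bromo-6-methoxy-4-[(1E)-3-[methoxy(methyl)amino]-3-oxoprop-1-en-1-yl]phenoxy}acetyl)-1,3-oxazolidin-2-one | O=C(COc1c(Br)cc(/C=C/C(=O)N(C)OC)cc1OC)N1[C@@H](Cc2ccccc2)COC1=O
F3 | step 6 | (4S)-4-benzyl-3-[(2S,3R)-2-{2-bromo-6-methoxy-4-[(1E)-3-[methoxy(methyl)amino]-3-oxoprop-1-en-1-yl]phenoxy}-3-hydroxy-3-[3-methoxy-4,5-bis(methoxymethoxy)phenyl]propanoyl]-1,3-oxazolidin-2-one | O=C([C@@H](Oc1c(Br)cc(/C=C/C(=O)N(C)OC)cc1OC)[C@H](O)c1cc(OC)c(OCOC)c(OCOC)c1)N1[C@@H](Cc2ccccc2)COC1=O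
F4 | step 9 | (2E)-3-[4-{[(1R,2R)-1,3-dihydroxy-1-[3-methoxy-4,5-bis(methoxymethoxy)phenyl]propan-2-yl]oxy}-3-methoxy-5-(4,4,5,5-tetramethyl-1,3,2-dioxaborolan-2-yl)phenyl]-N-methoxy-N-methylprop-2-enamide | OC[C@@H](Oc1c(B2OC(C)(C)C(C)(C)O2)cc(/C=C/C(=O)N(C)OC)cc1OC)[C@H](O)c1cc(OC)c(OCOC)c(OCOC)c1
F5 | step 9 | (2E)-3-[4-{[(1R,2R)-1,3-dihydroxy-1-[3-methoxy-4,5-bis(methoxymethoxy)phenyl]propan-2-yl]oxy}-3-hydroxy-5-methoxyphenyl]-N-methoxy-N-methylprop-2-enamide | OC[C@@H](Oc1c(O)cc(/C=C/C(=O)N(C)OC)cc1OC)[C@H](O)c1cc(OC)c(OCOC)c(OCOC)c1
F6 | step 9 | (2E)-3-[(2R,3R)-2-(hydroxymethyl)-8-methoxy-3-[3-methoxy-4,5-bis(methoxymethoxy)phenyl]-2,3-dihydro-1,4-benzodioxin-6-yl]-N-methoxy-N-methylprop-2-enamide | OC[C@H]1Oc2c(OC)cc(/C=C/C(=O)N(C)OC)cc2O[C@@H]1c1cc(OC)c(OCOC)c(OCOC)c1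
F7 | step 11 | (2E)-3-[(2R,3R)-3-(3,4-dihydroxy-5-methoxyphenyl)-2-(hydroxymethyl)-8-methoxy-2,3-dihydro-1,4-benzodioxin-6-yl]-N-methoxy-N-methylprop-2-enamide | OC[C@H]1Oc2c(OC)cc(/C=C/C(=O)N(C)OC)cc2O[C@@H]1c1cc(OC)c(O)c(O)c1
F8 | step 4 | (2E)-3-(3-bromo-4-hydroxy-5-methoxyphenyl)-N-methoxy-N-methylprop-2-enamide | CON(C)C(=O)/C=C/c1cc(Br)c(O)c(OC)c1
F9 | step 4 | ethyl 3-[3-methoxy-4,5-bis(methoxymethoxy)phenyl]-3-oxopropanoate | CCOC(=O)CC(=O)c1cc(OC)c(OCOC)c(OCOC)c1
F10 | step 4 | ethyl 2-chloro-3-[3-methoxy-4,5-bis(methoxymethoxy)phenyl]-3-oxopropanoate (racemic) | CCOC(=O)C(Cl)C(=O)c1cc(OC)c(OCOC)c(OCOC)c1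
A1 | alternative 1 | ethyl (2R,3S)-2,3-dihydroxy-3-[3-methoxy-4,5-bis(methoxymethoxy)phenyl]propanoate | CCOC(=O)[C@H](O)[C@@H](O)c1cc(OC)c(OCOC)c(OCOC)c1
A2 | alternative 2 | (2E)-3-(3,4-dihydroxy-5-methoxyphenyl)prop-2-enal (5-hydroxyconiferaldehyde) | O=C/C=C/c1cc(O)c(O)c(OC)c1
A3 | alternative 2 | (2E)-3-[4-hydroxy-3-methoxy-5-(methoxymethoxy)phenyl]prop-2-en-1-ol | OC/C=C/c1cc(OC)c(O)c(OCOC)c1
A4 | alternative 2 | rac-(2E)-3-[(2R*,3R*)-3-[4-hydroxy-3-methoxy-5-(methoxymethoxy)phenyl]-2-(hydroxymethyl)-8-methoxy-2,3-dihydro-1,4-benzodioxin-6-yl]prop-2-enal (racemate, one enantiomer drawn) | OC[C@H]1Oc2c(OC)cc(/C=C/C=O)cc2O[C@@H]1c1cc(OC)c(O)c(OCOC)c1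
A5 | alternative 3 | ethyl 6-(1,3-dioxolan-2-yl)-8-methoxy-3-[3-methoxy-4,5-bis(methoxymethoxy)phenyl]-1,4-benzodioxine-2-carboxylate | CCOC(=O)C1=C(c2cc(OC)c(OCOC)c(OCOC)c2)Oc2cc(C3OCCO3)cc(OC)c2O1
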